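## The problem

Arthonioic acid (15) is a depside: two benzoic acid units, each with a 2-oxoheptyl chain at C6 and oxygens at C2 and C4, joined by an aryl ester from the carboxyl of ring A to O4 of ring B. Ring A carries two free phenols, while ring B carries a methyl ether at O2 and the free carboxylic acid. The target has no stereocentre, so the task is regiochemical and chemoselective. The two rings share one carbon skeleton but differ at every oxygen, and the central ester must be formed at a carbonyl flanked by two ortho substituents.

Several groups will not survive rough treatment: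
- The aryl ester is open to nucleophiles.
- The 2,4-dihydroxybenzoic acid unit loses CO2 easily.
- Each benzylic ketone sits ortho to a carboxyl derivative. Base can drive an intramolecular Claisen condensation to a naphthalene-1,3-diol, and acid can cause enol lactonisation to a 3-pentylisocoumarin, which for ring A would expel ring B.

The ketones therefore have to stay masked through every basic step and be released under mild acid only.

The feature that opens the molecule is that each ring is a 6-alkyl-2,4-dioxygenated benzoate, the dehydrogenated form of a 6-alkyl-2,4-dioxocyclohexane-1-carboxylate. Such a dione forms in one operation when a malonate closes the ring C1–C6 and C2–C3 bonds onto an alk-3-en-2-one. Its two stereocentres (C1 and C6) vanish on aromatisation, so they need no control. Because both rings have the same skeleton, one annulation product can feed both halves. After aromatisation the hydrogen-bonded O2 and the free O4 differ enough in reactivity to tell the rings apart.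

## Retrosynthesis

**Unmasking (15 from 14 from 13).** No skeletal bond is cut. The last operations remove three O-benzyl groups (two phenol ethers on ring A, the ester on ring B) and, before that, two dioxolanes. Ending with a neutral hydrogenolysis of diketone 14 frees all acidic functions at once and leaves only a volatile hydrocarbon beside the product. The ketones are released one step earlier from bis-ketal 13, while the molecule is still neutral and easy to purify. The forward steps must leave the aryl ester and the aliphatic ketones untouched, and the acid must be mild enough not to start enol lactonisation.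

**O2–CH3 bond of ring B (13 from 12).** The methyl ether is placed after the depside bond. Methylating first would need a protect, methylate, deprotect sequence at the more reactive O4. In depside 12 that oxygen already carries the ring A acyl group, so the only phenol left is the one to be methylated. The forward step must methylate a hydrogen-bonded phenol with carbonate base without touching the aryl ester, whose carbonyl is shielded by two ortho substituents.

**Depside C(=O)–O bond (12 from 11 and 9).** Cutting the central ester halves the molecule into acid 11 and phenol 9. This cut is preferred over any ring-forming alternative on the intact depside because both halves derive from the same arene, 9. The forward reaction must activate a hindered acid under non-acidic conditions and acylate O4 of 9 (free, para to the ester, more acidic) in preference to the chelated O2.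

**Protecting-group change on ring A (11 from 10 from 9).** Acid 11 comes from tribenzyl compound 10 by cleavage of the benzyl ester, and 10 from 9 by benzylation of both phenols. Benzyl ethers are chosen because they leave together with the ring B benzyl ester at the end. The forward sequence asks for saponification of a hindered ester in the presence of a base-stable ketal.

**Aromatisation retron (9 from 8).** Adding two hydrogens to arene 9 gives cyclohexanedione 8. This trades a tetrasubstituted benzene for a ring that can be built by carbonyl chemistry. The oxidant must remove two hydrogens without hydrogen halide (the dioxolane) and without a hydrogen-transfer catalyst (the benzyl ester).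

**Ring construction (8 from 5 and 6 via 7).** The C1–C6 bond is cut as a Michael addition and the C2–C3 bond as a Claisen closure, leading to enone 5 and malonate 6 through open-chain adduct 7. The neighbouring pair C1–C6 and C3–C4 (a keto ester adding to an enoate) leads to the same dione. The malonate version is preferred because 6 is symmetric, so the closure poses no regiochemical question, and 5 is one step from an aldehyde with a commercial ylide. The precursor is far simpler: an acyclic enone and a commodity diester. The forward step needs conjugate addition to outrun γ-deprotonation of 5, and exactly one equivalent of base.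

**Enone (5 from 3 and 4; 3 from 2 from 1).** The C3=C4 double bond of 5 is cut as a Wittig olefination of aldehyde 3 with stabilised ylide 4. Aldehyde 3 comes from ester 2 by partial reduction, and 2 from β-keto ester 1 by ketalisation. Compound 1 already holds all seven carbons of the oxoheptyl chain with the ketone in place, so the first step installs the mask that lasts until step 10.

## Roads not taken

**Alternative 1:** Ring A is cut at its C1–C6 bond on the intact ester. The open-chain aryl 3,5,7-trioxo ester A1, already attached to ring B, would cyclise with mild base such as Cs2CO3. The C2 carbanion adds to the C7 ketone, and dehydration and enolisation give resorcylate A2.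
- Merits: ring A needs no protecting groups, no dehydrogenation and no esterification at a hindered carbonyl, because the ester bond is made while the acyl part is still an unhindered β-keto ester. In these respects it is better than the chosen plan.
- Weak points: A1 is a labile polyketone whose assembly takes several steps. Its aryl ester is an activated acyl donor, so lactonisation of the C5 enol to a 4-hydroxy-2-pyrone, or Claisen C-acylation, would expel ring B as a phenoxide and compete with the aldol. Ring B must still be made separately with its O2 and O4 told apart, so nothing is shared between the halves.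
- Comparison: the chosen plan pays with benzyl protection of ring A and a hindered coupling. In return every intermediate is a stable, isolable compound, and one arene (9) supplies both rings.

**Alternative 2:** Ring B is kept aromatic from the start, and the ring C6–CH2 and C1–carboxyl bonds are cut together. CsF would release an aryne from silyl triflate A3, and this would insert into a C–C bond of malonate 6 to give homophthalate A4. The methoxy group steers the malonate carbon to the distal aryne carbon.
- Merits: two C–C bonds form on a preformed arene in one step. There is no oxidation-state adjustment and no γ-elimination hazard, which is better than the chosen key step on both counts.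
- Weak points: A3 needs a multi-step preparation from a phloroglucinol derivative with three differentiated oxygens and an ortho silyl group. The side chain arrives as a benzyl acetate, not as the ketone, so A4 needs an ester-to-ketone conversion next to a second benzyl ester and a doubly activated methylene. The step closes no ring and does nothing for ring A.
- Comparison: the chosen plan delivers the chain complete, with the ketone masked, from cheap materials, and uses the same step for both rings.

**Alternative 3:** Ring B is cut at C1–C2 and C5–C6. Thermal [4+2] cycloaddition of ketene-acetal diene A5 with alkynoate A6, then loss of methanol and desilylation, would give phenol A7.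
- Merits: the arene forms without a separate oxidation, and the 2-methoxy-4-hydroxy pattern of ring B arrives in one step. That is better than the chosen plan, which needs a dehydrogenation (step 5) and a late selective methylation (step 9).
- Weak points: A6 is a β-alkyl alkynoate with a single activating group, a poor dienophile that would need forcing conditions while A5 is hydrolytically fragile. A6 needs its own synthesis through a propargylic ketal prone to allene isomerisation. Ring A, with two free phenols, would need a second diene or a demethylation.
- Comparison: the chosen plan relies on a polar addition to an enone that is well behaved with malonates, uses commercial reagents, and draws ring A from the same intermediate.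

Key step: step 4

Assumption: compounds 1, 4 and 6 are purchased. Dione 8 is written as one enol tautomer and is racemic, and its stereocentres disappear in step 5.

## Route

Step 1
Reactants: 1 ethyl 3-oxooctanoate
Product: 2 ethyl 2-(2-pentyl-1,3-dioxolan-2-yl)acetate
Conditions: HOCH2CH2OH (3 equiv), p-TsOH·H2O (cat.), PhMe, reflux, Dean–Stark
Reagents that add atoms: ethylene glycol, OCCO
Why: Acid-catalysed ketalisation with azeotropic removal of water; the ketone of a β-keto ester ketalises readily and the ester is untouched.

Step 2
Reactants: 2 ethyl 2-(2-pentyl-1,3-dioxolan-2-yl)acetate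
Product: 3 2-(2-pentyl-1,3-dioxolan-2-yl)acetaldehyde
Conditions: i-Bu2AlH (1.05 equiv), CH2Cl2, −78 °C; MeOH, then aq. potassium sodium tartrate
Reagents that add atoms: none
Why: Partial ester reduction; the aluminium hemiacetal is held at −78 °C by chelation to a dioxolane oxygen and collapses to the aldehyde only on work-up. The aldehyde should be used crude.

Step 3
Reactants: 3 2-(2-pentyl-1,3-dioxolan-2-yl)acetaldehyde; 4 1-(triphenylphosphoranylidene)propan-2-one
Product: 5 (E)-5-(2-pentyl-1,3-dioxolan-2-yl)pent-3-en-2-one
Conditions: 4 (1.2 equiv), PhMe, 60 °C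
Reagents that add atoms: none
Why: Wittig olefination with a stabilised ylide, which should give the E-enone; the neutral medium avoids β-elimination of the ketal aldehyde.

Step 4
Reactants: 5 (E)-5-(2-pentyl-1,3-dioxolan-2-yl)pent-3-en-2-one; 6 dibenzyl malonate
Product: 8 benzyl trans-2-hydroxy-4-oxo-6-[(2-pentyl-1,3-dioxolan-2-yl)methyl]cyclohex-2-ene-1-carboxylate (racemic), via Michael adduct 7 (not isolated)
Conditions: 6 (1.1 equiv), NaH (1.05 equiv), THF, 0 °C; then 5, 0 °C to reflux; cold 0.5 M HCl to pH 4
Reagents that add atoms: none
Why: Sodium dibenzyl malonate, preformed with slightly less NaH than malonate so that neither hydride nor free alkoxide remains, adds in a Michael reaction to C4 of enone 5 and forms the future ring C1–C6 bond of adduct 7. Proton transfer then gives a small concentration of the methyl ketone enolate, which attacks one benzyl ester in a 6-exo-trig Dieckmann (Claisen) closure and forms the C2–C3 bond; the enolate of the internal methylene could only close a four-membered ring. The expelled benzyloxide deprotonates the strongly acidic 1,3-dione, which makes the sequence irreversible and pulls both equilibria forward. The closest known reaction type is the malonate addition and ring closure onto alk-3-en-2-ones that gives dihydroresorcylates, here run with benzyl esters in an aprotic solvent to avoid ester exchange. C6 forms without control (racemic), and C1, the acidic carbon between ester and ketone, equilibrates to the trans isomer with both substituents equatorial; neither centre survives step 5. The selectivity needed is conjugate addition over γ-deprotonation of 5, which would expel a dioxolane oxygen; the soft, weakly basic malonate anion and the absence of excess base should secure it, and once 7 has formed this elimination is no longer possible.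

Step 5
Reactants: 8 benzyl trans-2-hydroxy-4-oxo-6-[(2-pentyl-1,3-dioxolan-2-yl)methyl]cyclohex-2-ene-1-carboxylate
Product: 9 benzyl 2,4-dihydroxy-6-[(2-pentyl-1,3-dioxolan-2-yl)methyl]benzoate
Conditions: DDQ (1.1 equiv), 1,4-dioxane (dry), 80 °C
Reagents that add atoms: none
Why: Quinone dehydrogenation; the dienol tautomer of 8 gives up hydride and a proton, and the gain of aromaticity drives the reaction. The medium is anhydrous and free of hydrogen halide, so the dioxolane and benzyl ester should survive, and the benzylic CH2 is meta to both hydroxyls, so no quinone methide can form.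

Step 6
Reactants: 9 benzyl 2,4-dihydroxy-6-[(2-pentyl-1,3-dioxolan-2-yl)methyl]benzoate
Product: 10 benzyl 2,4-bis(benzyloxy)-6-[(2-pentyl-1,3-dioxolan-2-yl)methyl]benzoate
Conditions: BnBr (2.5 equiv), K2CO3 (3 equiv), DMF, 60 °C
Reagents that add atoms: benzyl bromide, BrCc1ccccc1
Why: Williamson ether synthesis; O4 reacts first, and warming carries the hydrogen-bonded O2 to completion. Ketal and ester are inert to carbonate.

Step 7
Reactants: 10 benzyl 2,4-bis(benzyloxy)-6-[(2-pentyl-1,3-dioxolan-2-yl)methyl]benzoate
Product: 11 2,4-bis(benzyloxy)-6-[(2-pentyl-1,3-dioxolan-2-yl)methyl]benzoic acid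
Conditions: KOH (10 equiv), DMSO/H2O (4:1), 90 °C; cold dilute HCl to pH 4, rapid extraction
Reagents that add atoms: potassium hydroxide, [K+].[OH-]
Why: Saponification; poorly solvated hydroxide in aqueous DMSO is the usual answer to benzoates with two ortho substituents. Aryl benzyl ethers and the dioxolane are stable to base, and the brief cold acidification should spare the ketal.

Step 8
Reactants: 11 2,4-bis(benzyloxy)-6-[(2-pentyl-1,3-dioxolan-2-yl)methyl]benzoic acid; 9 benzyl 2,4-dihydroxy-6-[(2-pentyl-1,3-dioxolan-2-yl)methyl]benzoate
Product: 12 benzyl 4-({2,4-bis(benzyloxy)-6-[(2-pentyl-1,3-dioxolan-2-yl)methyl]benzoyl}oxy)-2-hydroxy-6-[(2-pentyl-1,3-dioxolan-2-yl)methyl]benzoate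
Conditions: 9 (1.1 equiv), DCC (1.2 equiv), DMAP (0.2 equiv), CH2Cl2, 0 °C to rt
Reagents that add atoms: none
Why: Steglich esterification under non-acidic conditions that the two dioxolanes tolerate. O4 of 9 is free, unhindered and the more acidic phenol, whereas O2 is tied up in a hydrogen bond to the ester carbonyl and flanked by it, so the bulky acyl donor should go to O4.

Step 9
Reactants: 12 benzyl 4-({2,4-bis(benzyloxy)-6-[(2-pentyl-1,3-dioxolan-2-yl)methyl]benzoyl}oxy)-2-hydroxy-6-[(2-pentyl-1,3-dioxolan-2-yl)methyl]benzoate
Product: 13 benzyl 4-({2,4-bis(benzyloxy)-6-[(2-pentyl-1,3-dioxolan-2-yl)methyl]benzoyl}oxy)-2-methoxy-6-[(2-pentyl-1,3-dioxolan-2-yl)methyl]benzoate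
Conditions: MeI (5 equiv), K2CO3 (3 equiv), DMF, rt
Reagents that add atoms: iodomethane, CI
Why: Williamson methylation of the only remaining phenol. The depside carbonyl has two ortho substituents and should resist carbonate and phenoxide, as in the classical permethylation of depsides.

Step 10
Reactants: 13 benzyl 4-({2,4-bis(benzyloxy)-6-[(2-pentyl-1,3-dioxolan-2-yl)methyl]benzoyl}oxy)-2-methoxy-6-[(2-pentyl-1,3-dioxolan-2-yl)methyl]benzoate
Product: 14 benzyl 4-{[2,4-bis(benzyloxy)-6-(2-oxoheptyl)benzoyl]oxy}-2-methoxy-6-(2-oxoheptyl)benzoate
Conditions: 1 M aq. HCl/THF (1:4), rt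
Reagents that add atoms: water, O
Why: Acid-catalysed hydrolysis of both dioxolanes; dilute aqueous acid at room temperature should leave the hindered aryl ester, the benzyl ester and the benzyl ethers intact.

Step 11
Reactants: 14 benzyl 4-{[2,4-bis(benzyloxy)-6-(2-oxoheptyl)benzoyl]oxy}-2-methoxy-6-(2-oxoheptyl)benzoate
Product: 15 arthonioic acid, 4-{[2,4-dihydroxy-6-(2-oxoheptyl)benzoyl]oxy}-2-methoxy-6-(2-oxoheptyl)benzoic acid
Conditions: H2 (1 atm), 10% Pd/C, EtOAc, rt
Reagents that add atoms: none
Why: Hydrogenolysis of the three O-benzyl groups; the aryl ester and the non-conjugated ketones are inert under these conditions, and the only co-product is volatile, so the acid-sensitive target needs no further treatment.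

## Compound list

1 | ethyl 3-oxooctanoate | CCCCCC(=O)CC(=O)OCC | starting material
2 | ethyl 2-(2-pentyl-1,3-dioxolan-2-yl)acetate | CCCCCC1(CC(=O)OCC)OCCO1 | intermediate
3 | 2-(2-pentyl-1,3-dioxolan-2-yl)acetaldehyde | CCCCCC1(CC=O)OCCO1 | intermediate
4 | 1-(triphenylphosphoranylidene)propan-2-one | CC(=O)C=P(c1ccccc1)(c1ccccc1)c1ccccc1 | starting material
5 | (E)-5-(2-pentyl-1,3-dioxolan-2-yl)pent-3-en-2-one | CCCCCC1(C/C=C/C(C)=O)OCCO1 | intermediate
6 | dibenzyl malonate | O=C(CC(=O)OCc1ccccc1)OCc1ccccc1 | starting material
7 | dibenzyl 2-[4-oxo-1-(2-pentyl-1,3-dioxolan-2-yl)pentan-2-yl]propanedioate (racemic; Michael adduct, not isolated) | CCCCCC1(CC(CC(C)=O)C(C(=O)OCc2ccccc2)C(=O)OCc2ccccc2)OCCO1 | intermediate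
8 | benzyl trans-2-hydroxy-4-oxo-6-[(2-pentyl-1,3-dioxolan-2-yl)methyl]cyclohex-2-ene-1-carboxylate (racemic; carboxylate and side chain on opposite faces, one enantiomer drawn) | O=C(OCc1ccccc1)[C@@H]1C(O)=CC(=O)C[C@H]1CC1(CCCCC)OCCO1 | intermediate
9 | benzyl 2,4-dihydroxy-6-[(2-pentyl-1,3-dioxolan-2-yl)methyl]benzoate | CCCCCC1(Cc2cc(O)cc(O)c2C(=O)OCc2ccccc2)OCCO1 | intermediate
10 | benzyl 2,4-bis(benzyloxy)-6-[(2-pentyl-1,3-dioxolan-2-yl)methyl]benzoate | CCCCCC1(Cc2cc(OCc3ccccc3)cc(OCc3ccccc3)c2C(=O)OCc2ccccc2)OCCO1 | intermediate
11 | 2,4-bis(benzyloxy)-6-[(2-pentyl-1,3-dioxolan-2-yl)methyl]benzoic acid | CCCCCC1(Cc2cc(OCc3ccccc3)cc(OCc3ccccc3)c2C(=O)O)OCCO1 | intermediate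
12 | benzyl 4-({2,4-bis(benzyloxy)-6-[(2-pentyl-1,3-dioxolan-2-yl)methyl]benzoyl}oxy)-2-hydroxy-6-[(2-pentyl-1,3-dioxolan-2-yl)methyl]benzoate | CCCCCC1(Cc2cc(OCc3ccccc3)cc(OCc3ccccc3)c2C(=O)Oc2cc(O)c(C(=O)OCc3ccccc3)c(CC3(CCCCC)OCCO3)c2)OCCO1 | intermediate
13 | benzyl 4-({2,4-bis(benzyloxy)-6-[(2-pentyl-1,3-dioxolan-2-yl)methyl]benzoyl}oxy)-2-methoxy-6-[(2-pentyl-1,3-dioxolan-2-yl)methyl]benzoate | CCCCCC1(Cc2cc(OCc3ccccc3)cc(OCc3ccccc3)c2C(=O)Oc2cc(OC)c(C(=O)OCc3ccccc3)c(CC3(CCCCC)OCCO3)c2)OCCO1 | intermediate
14 | benzyl 4-{[2,4-bis(benzyloxy)-6-(2-oxoheptyl)benzoyl]oxy}-2-methoxy-6-(2-oxoheptyl)benzoate | CCCCCC(=O)Cc1cc(OCc2ccccc2)cc(OCc2ccccc2)c1C(=O)Oc1cc(OC)c(C(=O)OCc2ccccc2)c(CC(=O)CCCCC)c1 | intermediate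
15 | arthonioic acid, 4-{[2,4-dihydroxy-6-(2-oxoheptyl)benzoyl]oxy}-2-methoxy-6-(2-oxoheptyl)benzoic acid (no stereocentre) | CCCCCC(=O)Cc1cc(O)cc(O)c1C(=O)Oc1cc(CC(=O)CCCCC)c(C(=O)O)c(OC)c1 | target

## Step count and risks

Total step count: 11. Longest linear sequence: 11 steps (1 to 11). Arene 9 is divided after step 5, one part is carried through steps 6 and 7 to acid 11, and the two parts are rejoined in step 8.

**Step 4 (key step).** The most likely failure is γ-deprotonation of enone 5 followed by vinylogous β-elimination, which opens the dioxolane before the malonate has added. A second concern is a slow Claisen closure in the aprotic medium, so that adduct 7 reverts by retro-Michael reaction on heating. The fallback changes the partners so that a less basic nucleophile meets a less acidic acceptor; it sets out from aldehyde 3 and returns at 8. Wittig reaction of 3 with benzyl (triphenylphosphoranylidene)acetate would give benzyl (E)-4-(2-pentyl-1,3-dioxolan-2-yl)but-2-enoate F1. Sodium benzyl acetoacetate (from benzyl acetoacetate and NaH in THF) would add to F1 to give dibenzyl 2-acetyl-3-[(2-pentyl-1,3-dioxolan-2-yl)methyl]pentanedioate F2. Claisen closure of its methyl ketone enolate onto the distal ester forms the C3–C4 bond instead of C2–C3 and leads to the same dione 8.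

**Step 5.** The dehydrogenation may stop short or be diverted into adducts between the quinone and the nucleophilic C3 of the dione, and the acidic hydroquinone formed may cost the dioxolane if moisture is present. The fallback sets out from 8 and returns at 9. Halogenation and dehydrohalogenation with CuBr2 (2.2 equiv) in MeCN should aromatise the ring; the hydrogen bromide released is expected to remove the ketal, and aqueous work-up would complete this to benzyl 2,4-dihydroxy-6-(2-oxoheptyl)benzoate F3. Re-ketalisation of F3 with ethylene glycol, triethyl orthoformate and catalytic p-TsOH at room temperature would restore 9 before any basic step.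

**Step 7.** Hydroxide attack at a carbonyl shielded by two ortho substituents may be too slow, and forcing it risks decomposition. The fallback sets out from 10 and returns at 11, and it avoids nucleophilic acyl substitution by oxygen altogether. LiAlH4 in THF would reduce the ester to {2,4-bis(benzyloxy)-6-[(2-pentyl-1,3-dioxolan-2-yl)methyl]phenyl}methanol F4. MnO2 in CH2Cl2 would give 2,4-bis(benzyloxy)-6-[(2-pentyl-1,3-dioxolan-2-yl)methyl]benzaldehyde F5. Pinnick oxidation (NaClO2, NaH2PO4, 2-methylbut-2-ene, t-BuOH/H2O) would give acid 11.

**Step 8.** Acyl transfer from the hindered acid may be slow enough for an O-to-N acyl shift in the activated intermediate to compete, and acylation of the chelated O2 or of both oxygens would erode the regioselectivity. The fallback fixes the oxygen pattern of ring B before coupling; it sets out from 9 and returns at 13, bypassing step 9.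
- TIPSCl and imidazole in DMF would silylate O4 selectively to benzyl 2-hydroxy-6-[(2-pentyl-1,3-dioxolan-2-yl)methyl]-4-[(triisopropylsilyl)oxy]benzoate F6.
- MeI and K2CO3 in acetone would give benzyl 2-methoxy-6-[(2-pentyl-1,3-dioxolan-2-yl)methyl]-4-[(triisopropylsilyl)oxy]benzoate F7.
- Bu4NF in THF at 0 °C would release benzyl 4-hydroxy-2-methoxy-6-[(2-pentyl-1,3-dioxolan-2-yl)methyl]benzoate F8.
- F8 has a single hydroxyl and would be coupled with 11 (DCC, DMAP) to give 13 directly.

**Step 10.** Acid may promote enol lactonisation of the freed ring A ketone onto the aryl ester, with expulsion of ring B as its phenol, or hydrolysis of the second ketal may lag. The fallback reverses the order of the two deprotections; it sets out from 13 and returns at 15. Hydrogenolysis of 13 (H2, 10% Pd/C, EtOAc) would give 4-({2,4-dihydroxy-6-[(2-pentyl-1,3-dioxolan-2-yl)methyl]benzoyl}oxy)-2-methoxy-6-[(2-pentyl-1,3-dioxolan-2-yl)methyl]benzoic acid F9. In F9 the free ortho hydroxyl of ring A is hydrogen-bonded to the depside carbonyl and makes it less electrophilic. Aqueous acetic acid in THF at 40 °C would then hydrolyse both ketals to give 15.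

## Further compounds

F1 | step 4 | benzyl (E)-4-(2-pentyl-1,3-dioxolan-2-yl)but-2-enoate | CCCCCC1(C/C=C/C(=O)OCc2ccccc2)OCCO1
F2 | step 4 | dibenzyl 2-acetyl-3-[(2-pentyl-1,3-dioxolan-2-yl)methyl]pentanedioate (racemic mixture of diastereomers) | CCCCCC1(CC(CC(=O)OCc2ccccc2)C(C(C)=O)C(=O)OCc2ccccc2)OCCO1
F3 | step 5 | benzyl 2,4-dihydroxy-6-(2-oxoheptyl)benzoate | CCCCCC(=O)Cc1cc(O)cc(O)c1C(=O)OCc1ccccc1
F4 | step 7 | {2,4-bis(benzyloxy)-6-[(2-pentyl-1,3-dioxolan-2-yl)methyl]phenyl}methanol | CCCCCC1(Cc2cc(OCc3ccccc3)cc(OCc3ccccc3)c2CO)OCCO1
F5 | step 7 | 2,4-bis(benzyloxy)-6-[(2-pentyl-1,3-dioxolan-2-yl)methyl]benzaldehyde | CCCCCC1(Cc2cc(OCc3ccccc3)cc(OCc3ccccc3)c2C=O)OCCO1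
F6 | step 8 | benzyl 2-hydroxy-6-[(2-pentyl-1,3-dioxolan-2-yl)methyl]-4-[(triisopropylsilyl)oxy]benzoate | CCCCCC1(Cc2cc(O[Si](C(C)C)(C(C)C)C(C)C)cc(O)c2C(=O)OCc2ccccc2)OCCO1
F7 | step 8 | benzyl 2-methoxy-6-[(2-pentyl-1,3-dioxolan-2-yl)methyl]-4-[(triisopropylsilyl)oxy]benzoate | CCCCCC1(Cc2cc(O[Si](C(C)C)(C(C)C)C(C)C)cc(OC)c2C(=O)OCc2ccccc2)OCCO1
F8 | step 8 | benzyl 4-hydroxy-2-methoxy-6-[(2-pentyl-1,3-dioxolan-2-yl)methyl]benzoate | CCCCCC1(Cc2cc(O)cc(OC)c2C(=O)OCc2ccccc2)OCCO1
F9 | step 10 | 4-({2,4-dihydroxy-6-[(2-pentyl-1,3-dioxolan-2-yl)methyl]benzoyl}oxy)-2-methoxy-6-[(2-pentyl-1,3-dioxolan-2-yl)methyl]benzoic acid | CCCCCC1(Cc2cc(O)cc(O)c2C(=O)Oc2cc(OC)c(C(=O)O)c(CC3(CCCCC)OCCO3)c2)OCCO1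
A1 | alternative 1 | benzyl 2-methoxy-6-[(2-pentyl-1,3-dioxolan-2-yl)methyl]-4-{[3,5,7-trioxo-8-(2-pentyl-1,3-dioxolan-2-yl)octanoyl]oxy}benzoate | CCCCCC1(CC(=O)CC(=O)CC(=O)CC(=O)Oc2cc(CC3(CCCCC)OCCO3)c(C(=O)OCc3ccccc3)c(OC)c2)OCCO1
A2 | alternative 1 | benzyl 4-({2,4-dihydroxy-6-[(2-pentyl-1,3-dioxolan-2-yl)methyl]benzoyl}oxy)-2-methoxy-6-[(2-pentyl-1,3-dioxolan-2-yl)methyl]benzoate | CCCCCC1(Cc2cc(O)cc(O)c2C(=O)Oc2cc(CC3(CCCCC)OCCO3)c(C(=O)OCc3ccccc3)c(OC)c2)OCCO1
A3 | alternative 2 | 2-methoxy-4-(methoxymethoxy)-6-(trimethylsilyl)phenyl trifluoromethanesulfonate | COCOc1cc(OC)c(OS(=O)(=O)C(F)(F)F)c([Si](C)(C)C)c1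
A4 | alternative 2 | benzyl 2-(2-benzyloxy-2-oxoethyl)-6-methoxy-4-(methoxymethoxy)benzoate | COCOc1cc(OC)c(C(=O)OCc2ccccc2)c(CC(=O)OCc2ccccc2)c1
A5 | alternative 3 | 1,1-dimethoxy-3-(trimethylsilyloxy)buta-1,3-diene | COC(OC)=CC(=C)O[Si](C)(C)C
A6 | alternative 3 | benzyl 4-(2-pentyl-1,3-dioxolan-2-yl)but-2-ynoate | CCCCCC1(CC#CC(=O)OCc2ccccc2)OCCO1
A7 | alternative 3 | benzyl 4-hydroxy-2-methoxy-6-[(2-pentyl-1,3-dioxolan-2-yl)methyl]benzoate | CCCCCC1(Cc2cc(O)cc(OC)c2C(=O)OCc2ccccc2)OCCO1
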